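The plan treats ring C of the anisyl-bearing flavone (unit 1) as a masked 3,5-diarylisoxazole. C2, C3 and C4 form the three-carbon span between the anisyl ring and C4a of ring A, with a heteroatom at each end, and they correspond to isoxazole C3, C4 and C5. A single [3+2] addition of 4-methoxybenzonitrile oxide to an ethynyl group on ring A forms C2–C3 and C4–O at once. The alkyne precursor already contains the C6 diaryl ether to a tert-butyl benzoate, both methoxy groups, and a benzyl ether on the future O1. Hydrogenolysis, then acid, turn the isoxazole into the pyranone. Unit 2 is added by Baker–Venkataraman chemistry.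

Key step: step 9

Remark: flavone numbering is used for both halves (unit 1 = the 4-methoxyphenyl flavone, unit 2 = the 5,7-dihydroxyflavone). The target has no stereocentre, so only C=N and C=C geometries of intermediates are specified. Boronic acid 2 is assumed to be a catalogue compound.

Step 1
Reactants: 1 syringaldehyde (4-hydroxy-3,5-dimethoxybenzaldehyde); 2 4-(tert-butoxycarbonyl)phenylboronic acid
Product: 3 tert-butyl 4-(4-formyl-2,6-dimethoxyphenoxy)benzoate
Conditions: 2 (2 equiv), Cu(OAc)2 (1 equiv, kept divalent by the air), pyridine (5 equiv), 4 Å MS, CH2Cl2, dry air, rt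
Reagents that add atoms: none
Why: Chan–Lam O-arylation (transmetalation to a divalent copper phenoxide, oxidation to trivalent copper, C–O reductive elimination) runs at room temperature, is known to accept acidic di-ortho-substituted phenols, and spares the aldehyde and tert-butyl ester, whereas displacement of fluoride from a merely ester-activated arene by this weak, hindered phenoxide would need forcing heat.

Step 2
Reactants: 3 tert-butyl 4-(4-formyl-2,6-dimethoxyphenoxy)benzoate
Product: 5 tert-butyl 4-(4-hydroxy-2,6-dimethoxyphenoxy)benzoate, via aryl formate 4 (not isolated)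
Conditions: mCPBA (1.5 equiv), CH2Cl2, 0 °C → rt; aq. Na2S2O3/NaHCO3 wash; then K2CO3 (0.1 equiv), MeOH, rt
Reagents that add atoms: mCPBA, O=C(OO)c1cccc(Cl)c1
Why: Baeyer–Villiger oxidation is used because a true Dakin reaction needs a free ortho or para hydroxyl that 3 lacks; the trioxygenated aryl group should migrate in preference to hydrogen in the Criegee adduct, and the labile aryl formate is then removed by catalytic methanolysis, after the peracid has been destroyed, without touching the tert-butyl ester.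

Step 3
Reactants: 5 tert-butyl 4-(4-hydroxy-2,6-dimethoxyphenoxy)benzoate
Product: 6 tert-butyl 4-(4-hydroxy-3-iodo-2,6-dimethoxyphenoxy)benzoate
Conditions: NIS (1.0 equiv), MeCN, −10 → 0 °C, dark
Reagents that add atoms: N-iodosuccinimide, O=C1CCC(=O)N1I
Why: In this electrophilic aromatic iodination only ring A is activated, and its two free positions are equivalent by symmetry, each ortho to OH and ortho/para to the methoxy groups, so one equivalent of NIS in the cold should stop at the mono-iodide and leave the benzoate ring alone.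

Step 4
Reactants: 6 tert-butyl 4-(4-hydroxy-3-iodo-2,6-dimethoxyphenoxy)benzoate
Product: 7 tert-butyl 4-[4-(benzyloxy)-3-iodo-2,6-dimethoxyphenoxy]benzoate
Conditions: BnBr (1.2 equiv), K2CO3 (1.5 equiv), DMF, rt
Reagents that add atoms: benzyl bromide, BrCc1ccccc1
Why: Williamson etherification installs a benzyl ether which, unlike an aryl acetate, survives the amine of step 5 and the methanolysis of step 6, so no free o-alkynylphenol can close to a benzofuran, and which leaves later in the same hydrogenolysis that opens the isoxazole.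

Step 5
Reactants: 7 tert-butyl 4-[4-(benzyloxy)-3-iodo-2,6-dimethoxyphenoxy]benzoate; 8 trimethylsilylacetylene
Product: 9 tert-butyl 4-{4-(benzyloxy)-2,6-dimethoxy-3-[(trimethylsilyl)ethynyl]phenoxy}benzoate
Conditions: 8 (2 equiv), PdCl2(PPh3)2 (5 mol %), CuI (10 mol %), Et3N–THF 1:1, 60 °C
Reagents that add atoms: none
Why: Sonogashira coupling should work because zerovalent palladium inserts into the reactive C–I bond despite the two ortho alkoxy groups and the slim copper acetylide makes little steric demand, as known for 2-iodo-1,3-dialkoxyarenes.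

Step 6
Reactants: 9 tert-butyl 4-{4-(benzyloxy)-2,6-dimethoxy-3-[(trimethylsilyl)ethynyl]phenoxy}benzoate
Product: 10 tert-butyl 4-[4-(benzyloxy)-3-ethynyl-2,6-dimethoxyphenoxy]benzoate
Conditions: K2CO3 (0.2 equiv), MeOH–THF 1:1, rt
Reagents that add atoms: none
Why: In this base-catalysed protodesilylation methoxide attacks silicon and the alkynyl anion is protonated by methanol, conditions under which the benzyl ether, diaryl ether and tert-butyl ester are inert.

Step 7
Reactants: 11 4-methoxybenzaldehyde
Product: 12 (E)-4-methoxybenzaldehyde oxime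
Conditions: NH2OH·HCl (1.2 equiv), NaOAc (1.3 equiv), EtOH–H2O, rt
Reagents that add atoms: hydroxylamine hydrochloride, NO.Cl
Why: Oxime condensation of an aromatic aldehyde under acetate buffer is routine and should give the thermodynamically preferred E isomer.

Step 8
Reactants: 12 (E)-4-methoxybenzaldehyde oxime
Product: 13 (Z)-N-hydroxy-4-methoxybenzenecarboximidoyl chloride
Conditions: NCS (1.0 equiv), DMF, rt; aqueous work-up
Reagents that add atoms: N-chlorosuccinimide, O=C1CCC(=O)N1Cl
Why: C-chlorination of the aldoxime with NCS is the standard route to hydroximoyl chlorides, and isolating 13 keeps all active chlorine away from the very electron-rich C8–H of ring A in the next step.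

Step 9
Reactants: 10 tert-butyl 4-[4-(benzyloxy)-3-ethynyl-2,6-dimethoxyphenoxy]benzoate; 13 (Z)-N-hydroxy-4-methoxybenzenecarboximidoyl chloride
Product: 15 tert-butyl 4-{4-(benzyloxy)-2,6-dimethoxy-3-[3-(4-methoxyphenyl)isoxazol-5-yl]phenoxy}benzoate, via 4-methoxybenzonitrile oxide 14 (not isolated)
Conditions: 13 (1.8 equiv), Et3N (2.0 equiv, syringe pump over 8 h), toluene (0.5 M in 10), 50 °C
Reagents that add atoms: none
Why: Et3N removes HCl from 13, and the resulting nitrile oxide 14 adds to the ethynyl group of 10 in a concerted, asynchronous Huisgen 1,3-dipolar cycloaddition in which the dipole carbon (future C2) bonds to the terminal alkyne carbon (C3) and the dipole oxygen bonds to the internal carbon (C4). The closest known reaction type is the addition of aryl nitrile oxides to arylacetylenes, the standard entry to 3,5-diarylisoxazoles. The five-membered ring is closed by the intermolecular [3+2] mode itself, both ring bonds arise in one suprafacial event, and the ring is aromatic as formed, so no oxidation is needed and no stereocentre arises. The step needs 3,5- over 3,4-regioselectivity: the anisyl-bearing dipole carbon avoids the internal carbon, which is shielded by the ortho OMe and OBn groups of ring A, and the terminal carbon carries the larger HOMO coefficient of this donor-substituted alkyne. Capture of 14 must also outrun its dimerisation, which slow base addition, an excess of 13 and a concentrated alkyne solution should secure. The benzyl ether, tert-butyl ester and diaryl ether are inert to Et3N and to the dipole.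

Step 10
Reactants: 15 tert-butyl 4-{4-(benzyloxy)-2,6-dimethoxy-3-[3-(4-methoxyphenyl)isoxazol-5-yl]phenoxy}benzoate
Product: 17 tert-butyl 4-{3-[(2Z)-3-amino-3-(4-methoxyphenyl)prop-2-enoyl]-4-hydroxy-2,6-dimethoxyphenoxy}benzoate, via phenolic isoxazole 16 (not isolated)
Conditions: H2 (1 atm), 10% Pd/C, EtOAc–EtOH 1:1, rt
Reagents that add atoms: none
Why: Catalytic hydrogenolysis should first remove the O-benzyl group and then cleave the weak N–O bond, the known reductive opening of 3,5-diarylisoxazoles to hydrogen-bonded (Z)-β-amino enones that leaves oxygen on C4 and nitrogen on C2, while the vinylogous amide, diaryl ether and tert-butyl ester resist these conditions.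

Step 11
Reactants: 17 tert-butyl 4-{3-[(2Z)-3-amino-3-(4-methoxyphenyl)prop-2-enoyl]-4-hydroxy-2,6-dimethoxyphenoxy}benzoate
Product: 19 4-{[5,7-dimethoxy-2-(4-methoxyphenyl)-4-oxo-4H-chromen-6-yl]oxy}benzoic acid, via flavone tert-butyl ester 18 (not isolated)
Conditions: TFA (10 vol %) in CH2Cl2, rt; then TFA raised to 50 vol %, rt → 35 °C
Reagents that add atoms: none
Why: This is the acid-mediated chromone closure of an o-hydroxyaryl enaminone by addition–elimination (6-endo attack of the phenol oxygen on protonated C2, then loss of ammonia as its salt to give the aromatic pyranone), followed in the stronger acid by alkyl–oxygen ionisation of the tert-butyl ester, so ester cleavage costs no separate step and the methyl ethers are untouched.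

Step 12
Reactants: 20 2',4',6'-trihydroxyacetophenone
Product: 21 1-[2,4-bis(benzyloxy)-6-hydroxyphenyl]ethan-1-one
Conditions: BnBr (2.05 equiv), K2CO3 (2.2 equiv), DMF, rt
Reagents that add atoms: benzyl bromide, BrCc1ccccc1
Why: Williamson etherification with two equivalents of halide should stop at the dibenzyl ether because the last hydroxyl is locked in a strong hydrogen bond to the acetyl carbonyl and is the least nucleophilic.

Step 13
Reactants: 19 4-{[5,7-dimethoxy-2-(4-methoxyphenyl)-4-oxo-4H-chromen-6-yl]oxy}benzoic acid; 21 1-[2,4-bis(benzyloxy)-6-hydroxyphenyl]ethan-1-one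
Product: 22 2-acetyl-3,5-bis(benzyloxy)phenyl 4-{[5,7-dimethoxy-2-(4-methoxyphenyl)-4-oxo-4H-chromen-6-yl]oxy}benzoate
Conditions: DCC (1.3 equiv), DMAP (0.2 equiv), CH2Cl2–DMF, rt
Reagents that add atoms: none
Why: Steglich esterification through the acylpyridinium ion acylates even chelated o-acetylphenols and avoids chlorinating agents that could activate the electron-rich pyranone carbonyl of unit 1.

Step 14
Reactants: 22 2-acetyl-3,5-bis(benzyloxy)phenyl 4-{[5,7-dimethoxy-2-(4-methoxyphenyl)-4-oxo-4H-chromen-6-yl]oxy}benzoate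
Product: 23 1-[2,4-bis(benzyloxy)-6-hydroxyphenyl]-3-(4-{[5,7-dimethoxy-2-(4-methoxyphenyl)-4-oxo-4H-chromen-6-yl]oxy}phenyl)propane-1,3-dione
Conditions: LiHMDS (3 equiv), THF, −78 → 0 °C; aq. HCl (1 M) quench
Reagents that add atoms: none
Why: In the Baker–Venkataraman rearrangement the methyl ketone enolate attacks the neighbouring aryl ester through a six-membered transition state and the acyl group shifts from O to C, and a bulky non-nucleophilic amide base is chosen so that nothing adds to C2 of the flavone already present.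

Step 15
Reactants: 23 1-[2,4-bis(benzyloxy)-6-hydroxyphenyl]-3-(4-{[5,7-dimethoxy-2-(4-methoxyphenyl)-4-oxo-4H-chromen-6-yl]oxy}phenyl)propane-1,3-dione
Product: 24 5,7-bis(benzyloxy)-2-(4-{[5,7-dimethoxy-2-(4-methoxyphenyl)-4-oxo-4H-chromen-6-yl]oxy}phenyl)-4H-chromen-4-one
Conditions: TsOH·H2O (10 mol %), toluene, 90 °C
Reagents that add atoms: none
Why: Acid-catalysed cyclodehydration of an o-hydroxydibenzoylmethane (hemiketal formation at the aroyl carbonyl, then loss of water) is the standard flavone closure, and catalytic sulfonic acid is mild enough to keep the benzyl ethers.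

Step 16
Reactants: 24 5,7-bis(benzyloxy)-2-(4-{[5,7-dimethoxy-2-(4-methoxyphenyl)-4-oxo-4H-chromen-6-yl]oxy}phenyl)-4H-chromen-4-one
Product: 25 cryptomerin B, 5,7-dihydroxy-2-(4-{[5-hydroxy-7-methoxy-2-(4-methoxyphenyl)-4-oxo-4H-chromen-6-yl]oxy}phenyl)-4H-chromen-4-one
Conditions: BCl3 (1 M in CH2Cl2, 8 equiv), C6HMe5 (6 equiv), CH2Cl2, −78 → 0 °C; then aq. HCl
Reagents that add atoms: none
Why: In this Lewis-acid ether cleavage BCl3 chelated between C4=O and the peri 5-OMe of unit 1 removes that methyl group selectively and also ionises both benzyl ethers of unit 2, with pentamethylbenzene trapping the benzyl cations, while the non-chelated methyl ethers at C7 and on the anisyl ring are not attacked by BCl3 at or below 0 °C.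

Compound list
1 | syringaldehyde | COc1cc(C=O)cc(OC)c1O | starting material
2 | 4-(tert-butoxycarbonyl)phenylboronic acid | CC(C)(C)OC(=O)c1ccc(B(O)O)cc1 | starting material
3 | tert-butyl 4-(4-formyl-2,6-dimethoxyphenoxy)benzoate | COc1cc(C=O)cc(OC)c1Oc1ccc(C(=O)OC(C)(C)C)cc1 | intermediate
4 | tert-butyl 4-[4-(formyloxy)-2,6-dimethoxyphenoxy]benzoate (not isolated) | COc1cc(OC=O)cc(OC)c1Oc1ccc(C(=O)OC(C)(C)C)cc1 | intermediate
5 | tert-butyl 4-(4-hydroxy-2,6-dimethoxyphenoxy)benzoate | COc1cc(O)cc(OC)c1Oc1ccc(C(=O)OC(C)(C)C)cc1 | intermediate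
6 | tert-butyl 4-(4-hydroxy-3-iodo-2,6-dimethoxyphenoxy)benzoate | COc1cc(O)c(I)c(OC)c1Oc1ccc(C(=O)OC(C)(C)C)cc1 | intermediate
7 | tert-butyl 4-[4-(benzyloxy)-3-iodo-2,6-dimethoxyphenoxy]benzoate | COc1cc(OCc2ccccc2)c(I)c(OC)c1Oc1ccc(C(=O)OC(C)(C)C)cc1 | intermediate
8 | trimethylsilylacetylene | C#C[Si](C)(C)C | starting material
9 | tert-butyl 4-{4-(benzyloxy)-2,6-dimethoxy-3-[(trimethylsilyl)ethynyl]phenoxy}benzoate | COc1cc(OCc2ccccc2)c(C#C[Si](C)(C)C)c(OC)c1Oc1ccc(C(=O)OC(C)(C)C)cc1 | intermediate
10 | tert-butyl 4-[4-(benzyloxy)-3-ethynyl-2,6-dimethoxyphenoxy]benzoate | COc1cc(OCc2ccccc2)c(C#C)c(OC)c1Oc1ccc(C(=O)OC(C)(C)C)cc1 | intermediate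
11 | 4-methoxybenzaldehyde | COc1ccc(C=O)cc1 | starting material
12 | (E)-4-methoxybenzaldehyde oxime | COc1ccc(/C=N/O)cc1 | intermediate
13 | (Z)-N-hydroxy-4-methoxybenzenecarboximidoyl chloride | COc1ccc(/C(Cl)=N/O)cc1 | intermediate
14 | 4-methoxybenzonitrile oxide (not isolated) | COc1ccc(C#[N+][O-])cc1 | intermediate
15 | tert-butyl 4-{4-(benzyloxy)-2,6-dimethoxy-3-[3-(4-methoxyphenyl)isoxazol-5-yl]phenoxy}benzoate | COc1ccc(-c2cc(-c3c(OCc4ccccc4)cc(OC)c(Oc4ccc(C(=O)OC(C)(C)C)cc4)c3OC)on2)cc1 | intermediate
16 | tert-butyl 4-{4-hydroxy-2,6-dimethoxy-3-[3-(4-methoxyphenyl)isoxazol-5-yl]phenoxy}benzoate (not isolated) | COc1ccc(-c2cc(-c3c(O)cc(OC)c(Oc4ccc(C(=O)OC(C)(C)C)cc4)c3OC)on2)cc1 | intermediate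
17 | tert-butyl 4-{3-[(2Z)-3-amino-3-(4-methoxyphenyl)prop-2-enoyl]-4-hydroxy-2,6-dimethoxyphenoxy}benzoate | COc1ccc(/C(N)=C/C(=O)c2c(O)cc(OC)c(Oc3ccc(C(=O)OC(C)(C)C)cc3)c2OC)cc1 | intermediate
18 | tert-butyl 4-{[5,7-dimethoxy-2-(4-methoxyphenyl)-4-oxo-4H-chromen-6-yl]oxy}benzoate (not isolated) | COc1ccc(-c2cc(=O)c3c(OC)c(Oc4ccc(C(=O)OC(C)(C)C)cc4)c(OC)cc3o2)cc1 | intermediate
19 | 4-{[5,7-dimethoxy-2-(4-methoxyphenyl)-4-oxo-4H-chromen-6-yl]oxy}benzoic acid | COc1ccc(-c2cc(=O)c3c(OC)c(Oc4ccc(C(=O)O)cc4)c(OC)cc3o2)cc1 | intermediate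
20 | 2',4',6'-trihydroxyacetophenone | CC(=O)c1c(O)cc(O)cc1O | starting material
21 | 1-[2,4-bis(benzyloxy)-6-hydroxyphenyl]ethan-1-one | CC(=O)c1c(O)cc(OCc2ccccc2)cc1OCc1ccccc1 | intermediate
22 | 2-acetyl-3,5-bis(benzyloxy)phenyl 4-{[5,7-dimethoxy-2-(4-methoxyphenyl)-4-oxo-4H-chromen-6-yl]oxy}benzoate | COc1ccc(-c2cc(=O)c3c(OC)c(Oc4ccc(C(=O)Oc5cc(OCc6ccccc6)cc(OCc6ccccc6)c5C(C)=O)cc4)c(OC)cc3o2)cc1 | intermediate
23 | 1-[2,4-bis(benzyloxy)-6-hydroxyphenyl]-3-(4-{[5,7-dimethoxy-2-(4-methoxyphenyl)-4-oxo-4H-chromen-6-yl]oxy}phenyl)propane-1,3-dione | COc1ccc(-c2cc(=O)c3c(OC)c(Oc4ccc(C(=O)CC(=O)c5c(O)cc(OCc6ccccc6)cc5OCc5ccccc5)cc4)c(OC)cc3o2)cc1 | intermediate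
24 | 5,7-bis(benzyloxy)-2-(4-{[5,7-dimethoxy-2-(4-methoxyphenyl)-4-oxo-4H-chromen-6-yl]oxy}phenyl)-4H-chromen-4-one | COc1ccc(-c2cc(=O)c3c(OC)c(Oc4ccc(-c5cc(=O)c6c(OCc7ccccc7)cc(OCc7ccccc7)cc6o5)cc4)c(OC)cc3o2)cc1 | intermediate
25 | cryptomerin B | COc1ccc(-c2cc(=O)c3c(O)c(Oc4ccc(-c5cc(=O)c6c(O)cc(O)cc6o5)cc4)c(OC)cc3o2)cc1 | target

Total step count: 16. Longest linear sequence: 13 (steps 1–6, 9–11, 13–16).

Steps most likely to fail

Step 9. Self-dimerisation of the dipole may outrun its capture by an alkyne flanked on both sides by ortho alkoxy groups, so that conversion stalls. The fallback builds the same isoxazole by condensation instead of cycloaddition. It sets out from 10 and comes back at 15. Acyl Sonogashira coupling of 10 with 4-methoxybenzoyl chloride (PdCl2(PPh3)2, CuI, Et3N, THF, rt) should give the ynone tert-butyl 4-{4-(benzyloxy)-2,6-dimethoxy-3-[3-(4-methoxyphenyl)-3-oxoprop-1-yn-1-yl]phenoxy}benzoate F1. 1,2-Condensation with NH2OH·HCl in pyridine–MeOH should give the acetylenic oxime tert-butyl 4-{4-(benzyloxy)-3-[(3Z)-3-(hydroxyimino)-3-(4-methoxyphenyl)prop-1-yn-1-yl]-2,6-dimethoxyphenoxy}benzoate F2. AuCl3-catalysed 5-endo-dig attack of the oxime oxygen on the alkyne carbon bound to ring A (CH2Cl2, 30 °C) then closes 15. This closure places nitrogen next to the anisyl carbon, as required.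

Step 1. Transmetalation and C–O reductive elimination may be too slow, because the phenoxide is crowded by two methoxy groups and drained by the para-formyl group. Protodeboronation and homocoupling would then consume the boronic acid. The fallback changes the ring A building block and the way its second oxygen is introduced. It sets out from 2 and comes back at 5, which also makes step 2 unnecessary. Copper-mediated arylation of commercial 4-bromo-2,6-dimethoxyphenol with 2 should give tert-butyl 4-(4-bromo-2,6-dimethoxyphenoxy)benzoate F3; this phenol is far more nucleophilic, and its bromide is inert at room temperature. Miyaura borylation (B2pin2, PdCl2(dppf), KOAc, dioxane, 90 °C) should give tert-butyl 4-[2,6-dimethoxy-4-(4,4,5,5-tetramethyl-1,3,2-dioxaborolan-2-yl)phenoxy]benzoate F4. Oxidation of the C–B bond (H2O2, THF–H2O, rt) then delivers 5.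

Step 16. Three processes could spoil the single global cleavage:
- incomplete cleavage of the non-chelated 7-O-benzyl ether;
- Friedel–Crafts transfer of benzyl cations to the phloroglucinol-type ring of unit 2;
- slow loss of a wanted methyl ether if the mixture has to be warmed.

The fallback separates the two kinds of ether cleavage. It sets out from 24 and comes back at 25. Hydrogenolysis (H2, 10% Pd/C, THF–MeOH, rt) should give 5,7-dihydroxy-2-(4-{[5,7-dimethoxy-2-(4-methoxyphenyl)-4-oxo-4H-chromen-6-yl]oxy}phenyl)-4H-chromen-4-one F5. A single chelation-directed demethylation of the peri 5-OMe (BCl3, CH2Cl2, −20 → 0 °C) then gives 25.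

Further compounds
F1 | step 9 | tert-butyl 4-{4-(benzyloxy)-2,6-dimethoxy-3-[3-(4-methoxyphenyl)-3-oxoprop-1-yn-1-yl]phenoxy}benzoate | COc1ccc(C(=O)C#Cc2c(OCc3ccccc3)cc(OC)c(Oc3ccc(C(=O)OC(C)(C)C)cc3)c2OC)cc1
F2 | step 9 | tert-butyl 4-{4-(benzyloxy)-3-[(3Z)-3-(hydroxyimino)-3-(4-methoxyphenyl)prop-1-yn-1-yl]-2,6-dimethoxyphenoxy}benzoate | COc1ccc(/C(C#Cc2c(OCc3ccccc3)cc(OC)c(Oc3ccc(C(=O)OC(C)(C)C)cc3)c2OC)=N/O)cc1
F3 | step 1 | tert-butyl 4-(4-bromo-2,6-dimethoxyphenoxy)benzoate | COc1cc(Br)cc(OC)c1Oc1ccc(C(=O)OC(C)(C)C)cc1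
F4 | step 1 | tert-butyl 4-[2,6-dimethoxy-4-(4,4,5,5-tetramethyl-1,3,2-dioxaborolan-2-yl)phenoxy]benzoate | COc1cc(B2OC(C)(C)C(C)(C)O2)cc(OC)c1Oc1ccc(C(=O)OC(C)(C)C)cc1
F5 | step 16 | 5,7-dihydroxy-2-(4-{[5,7-dimethoxy-2-(4-methoxyphenyl)-4-oxo-4H-chromen-6-yl]oxy}phenyl)-4H-chromen-4-one | COc1ccc(-c2cc(=O)c3c(OC)c(Oc4ccc(-c5cc(=O)c6c(O)cc(O)cc6o5)cc4)c(OC)cc3o2)cc1
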